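Left-handed material obeys a conservation rule: left-handed substrate plus left-handed product falls by conversion of that product into its mirror image, and the two mirror images, being of equal energy, exchange with one constant in both directions.

| flask | left-handed substrate | right-handed substrate | partner | precatalyst | remark | time |
|---|---|---|---|---|---|---|
| grey | 11 mM | 11 mM | 13.2 mM (fed, over 15 h) | 9.5 µM | run made earlier; the fed solution adds 0.50 times the starting volume |  |
| red | 11 mM | 11 mM | 13.2 mM (fed, over 15 h) | 14 µM | run made earlier; the fed solution adds 0.50 times the starting volume |  |
| violet | 5.5 mM | 5.5 mM | 13.2 mM (fed, over 15 h) | 19 µM | run made earlier; the fed solution adds 0.50 times the starting volume |  |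
| dawn | 11 mM | 11 mM | 13.2 mM (fed, over 15 h) | 19 µM | the fed solution adds 0.50 times the starting volume | 2.5 d |
| spring | 11 mM | 11 mM | 13.2 mM (fed, over 4.0 h) | 19 µM | the fed solution adds 0.50 times the starting volume | 2.5 d |

| run | time / d | left-handed product / % | right-handed product / % | left-handed substrate / % |
|---|---|---|---|---|
| grey | 0.625 | 0 | 0.1 | 49.8 |
| grey | 1.25 | 1.3 | 1.2 | 48.3 |
| grey | 2.08 | 3.2 | 2.4 | 45.0 |
| grey | 2.50 | 3.8 | 3.0 | 43.4 |
| red | 0.208 | 0 | 0.2 | 49.7 |
| red | 0.500 | 0.3 | 0.5 | 49.7 |
| red | 1.04 | 1.1 | 0.5 | 48.4 |
| red | 2.50 | 5.7 | 4.9 | 40.7 |
| violet | 0.333 | 0 | 0.1 | 49.7 |
| violet | 0.833 | 1.1 | 0.3 | 48.0 |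
| violet | 1.67 | 5.2 | 4.5 | 41.4 |
| violet | 2.50 | 10.3 | 8.9 | 33.6 |

(standard deviation of a reading: 0.3 percentage points)

- free catalyst is single-handed; left-handed substrate and right-handed substrate are mirror images of each other, charged as a racemate, each of them at the stated concentration
- every charge counts on the volume at the start, and the solution that is fed holds the whole dose
- the numbers in the tables scatter by 0.3 percentage points (one standard deviation)
- an excess is the difference of the two amounts in percent of their sum
- an excess is below zero if the other one leads

1. the winner by excess of left-handed product over right-handed product in the product; "neither" if no more than 2 percentage points parts them (dawn / spring / neither)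
2. excess of left-handed product over right-handed product in the product at the end, dawn
3. excess of left-handed product over right-handed product in the product at the end, spring

In violet, from 1.67 d to 2.50 d, left-handed substrate lost 7.8 percentage points while left-handed product gained 5.1 points. The whole catalyst charge amounts to 0.173 % of the substrates, less than that gap, so I booked the gap as crossing between the products. Dividing it by the mean product difference, 1.1 points, and by the time gave 3.10 /d, the leak constant, the share of the product difference crossing per day.

Next I took red, whose substrate charge matches dawn's. From 1.04 d to 2.50 d, counting lost left-handed substrate as left-handed product formed, the product was formed with an excess of 71.1 %. Its growth, product formed per day over product standing at the end, was 0.582 /d; violet gave 0.596 /d, about the same. The difference relaxes with a half-life of 0.112 d, short against 2.5 d, so I balanced its formation against its decay. That gave an end excess of formation excess times growth over twice the leak constant: 6.67 %.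

The weak link was the leak constant, since 1.1 points carries a scatter of 0.3 points. Red gave 3.03 /d, close to it, so I kept about 6.67 % for dawn and spring alike. The leak constant stands inversely to that difference and the end excess inversely to the leak constant, so the excess rises with the difference, and moving the difference by 0.3 points either way gave 4.77 % to 8.58 %.

The forecast stood above my figure, with 8 % for dawn, 9 % for spring and the verdict neither, holding that “Faster feeding mainly shifts the timing”.

Dawn ended at 5.42 % and spring at 4.75 %, so the answer was neither.

    free catalyst + left-handed substrate ⇌ catalyst intermediate A (K = 160 /M, k = 40.0 /M/s)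
    free catalyst + right-handed substrate ⇌ catalyst intermediate B (K = 57.0 /M, k = 43.0 /M/s)
    partner + catalyst intermediate A → free catalyst + left-handed product (k = 0.430 /M/s)
    partner + catalyst intermediate B → free catalyst + right-handed product (k = 0.150 /M/s)
    left-handed product ⇌ right-handed product (k = 4.50 × 10⁻⁵ /s)
    free catalyst → spent catalyst (k = 4.10 × 10⁻⁷ /s)
    partner + precatalyst → free catalyst + spent reagent (k = 0.00100 /M/s)

In dawn the excess had stood at 34.0 % after 0.625 d. The neighbour flask, like spring but with 53 mM of partner, ended at an excess of 0.0674 %, a product difference of 0.04 points. Multiplied by my leak constant, itself a reading with its scatter, that gives an estimated crossing of 0.00124 /d of the charge.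

The data were generated by integration on assumed constants; noise was put on by code.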